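The whole plan rests on inserting C12 between C11 and C8 (prostaglandin numbering). The ring C8–C9–C10–C11–C12 is made from the cyclobutanone C8–C9–C10–C11 by a diazoalkane ring expansion. The diazo carbon becomes C12 and already carries the whole 3-oxooctyl chain as a ketal, so one operation forms C11–C12 and C8–C12, sets the ring size and joins ring and ω-chain. The precursor, a 2,2-dichloro-3-alkoxy-4-alkylcyclobutanone, exploits the 1,3-relation of the C9 oxygen and the C11 carbonyl and the cis C8/C9 pair: both centres come from one dichloroketene cycloaddition to a Z enol ether of a purchased chiral alcohol. The C10 chlorines steer C8 migration and later block aldol dehydration.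

Key step: step 12

Remark on numbering: prostaglandin numbering is used for all intermediates (C1 carboxyl, C5=C6 Z-alkene, ring C8 to C12, C9 hydroxyl, C11 and C15 ketones). R* = (R)-1-(2,4,6-triisopropylphenyl)ethyl.

Assumption: dichloroketene is taken to approach the Z enol ether in its s-trans conformation, anti to the aryl group of the auxiliary, with the benzylic C–H eclipsing the enol ether plane. On this model the (R)-alcohol should give the (8S,9R) pair. Should the facial sense prove opposite, the equally available (S)-alcohol is used without other change.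

Step 1
Reactants: 1 hex-5-ynoic acid
Product: 2 tert-butyl hex-5-ynoate
Conditions: isobutylene, H2SO4 (cat.), CH2Cl2, –20 °C → rt, sealed tube
Reagents that add atoms: isobutylene, CC(C)=C
Why: Acid-catalysed addition of the carboxylic acid to isobutylene should give the tert-butyl ester, a protecting group that resists the organolithium steps and leaves with acid in step 13.

Step 2
Reactants: 2 tert-butyl hex-5-ynoate
Product: 3 tert-butyl 7-hydroxyhept-5-ynoate
Conditions: LiN(i-Pr)2 (1.05 equiv), THF, –78 °C; (CH2O)n, –78 °C → rt; aq. NH4Cl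
Reagents that add atoms: paraformaldehyde (formaldehyde unit), C=O
Why: The terminal alkyne C–H is the most acidic site, so the lithium acetylide should form and add to formaldehyde (acetylide hydroxymethylation) while the hindered tert-butyl ester is spared at low temperature.

Step 3
Reactants: 3 tert-butyl 7-hydroxyhept-5-ynoate
Product: 4 tert-butyl (Z)-7-hydroxyhept-5-enoate
Conditions: H2 (1 atm), Pd/CaCO3 poisoned with Pb(OAc)2, quinoline, EtOAc, rt
Reagents that add atoms: none
Why: Syn delivery of H2 on the poisoned palladium surface (Lindlar semihydrogenation) should stop at the alkene and set the Z geometry of C5=C6.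

Step 4
Reactants: 4 tert-butyl (Z)-7-hydroxyhept-5-enoate
Product: 5 tert-butyl (Z)-7-bromohept-5-enoate
Conditions: CBr4, PPh3, CH2Cl2, 0 °C
Reagents that add atoms: carbon tetrabromide, BrC(Br)(Br)Br
Why: Appel bromination displaces the oxyphosphonium ion of the primary allylic alcohol by SN2 at 0 °C, which should preserve the Z alkene and avoid allylic transposition.

Step 5
Reactants: 6 (R)-1-(2,4,6-triisopropylphenyl)ethanol, 7 trichloroethylene, 5 tert-butyl (Z)-7-bromohept-5-enoate
Product: 10 tert-butyl (Z)-9-[(R)-1-(2,4,6-triisopropylphenyl)ethoxy]non-5-en-8-ynoate, via dichlorovinyl ether 8 (not isolated), via lithium alkoxyacetylide 9 (not isolated)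
Conditions: KH (1.05 equiv), THF, 0 °C → rt; Cl2C=CHCl, –50 °C → rt; n-BuLi (2.05 equiv), –78 → –40 °C; 5 (0.9 equiv), HMPA, –78 °C → rt
Reagents that add atoms: none
Why: The potassium alkoxide of 6 adds to dichloroacetylene formed from 7 to give 8, n-BuLi then effects dehydrochlorination and Cl/Li exchange to the alkoxyacetylide 9, and SN2 alkylation of 9 by the reactive allylic bromide 5 (acetylide alkylation) should give the ynol ether with the Z alkene and the auxiliary stereocentre untouched.

Step 6
Reactants: 10 tert-butyl (Z)-9-[(R)-1-(2,4,6-triisopropylphenyl)ethoxy]non-5-en-8-ynoate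
Product: 11 tert-butyl (5Z,8Z)-9-[(R)-1-(2,4,6-triisopropylphenyl)ethoxy]nona-5,8-dienoate
Conditions: H2 (1 atm), Pd/BaSO4, pyridine, rt, stopped after one equivalent
Reagents that add atoms: none
Why: Semihydrogenation of the electron-rich ynol ether on poisoned palladium by syn addition of H2 should give the Z enol ether needed for the cis C8/C9 relation without touching the existing disubstituted alkene.

Step 7
Reactants: 11 tert-butyl (5Z,8Z)-9-[(R)-1-(2,4,6-triisopropylphenyl)ethoxy]nona-5,8-dienoate
Product: 12 tert-butyl (Z)-7-[(1S,2R)-3,3-dichloro-4-oxo-2-[(R)-1-(2,4,6-triisopropylphenyl)ethoxy]cyclobutyl]hept-5-enoate (cis-disubstituted, used crude)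
Conditions: Cl3CCOCl (1.5 equiv, slow addition), Zn–Cu couple, Et2O, 0 °C → rt
Reagents that add atoms: trichloroacetyl chloride, ClC(Cl)(Cl)C(=O)Cl
Why: In this thermal ketene–alkene [2+2] cycloaddition the ketene carbonyl carbon bonds to the nucleophilic enol ether β-carbon (C8) and the CCl2 carbon to C9, suprafacial addition to the Z enol ether makes C8 and C9 cis, the aryl group of the auxiliary shields one face so that the (8S,9R) pair should form, and the far more nucleophilic enol ether should react in preference to the C5=C6 alkene.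

Step 8
Reactants: 13 ethyl 4-chloro-4-oxobutanoate, 14 pentylmagnesium bromide
Product: 15 ethyl 4-oxononanoate
Conditions: Fe(acac)3 (3 mol %), THF, –78 °C
Reagents that add atoms: none
Why: Fe(acac)3-catalysed acylation of the Grignard reagent by the acid chloride at –78 °C is much faster than addition to the ester or to the ketone formed, so the γ-keto ester should result.

Step 9
Reactants: 15 ethyl 4-oxononanoate
Product: 16 ethyl 3-(2-pentyl-1,3-dioxolan-2-yl)propanoate
Conditions: HOCH2CH2OH, TsOH (cat.), toluene, reflux, Dean–Stark trap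
Reagents that add atoms: ethylene glycol, OCCO
Why: Acid-catalysed ketalisation with azeotropic removal of water masks the C15 ketone as a dioxolane that should survive hydride, hydrazine and the diazo stage.

Step 10
Reactants: 16 ethyl 3-(2-pentyl-1,3-dioxolan-2-yl)propanoate
Product: 17 3-(2-pentyl-1,3-dioxolan-2-yl)propanal
Conditions: i-Bu2AlH (1.05 equiv), CH2Cl2, –78 °C; Rochelle salt work-up
Reagents that add atoms: none
Why: At –78 °C the tetrahedral aluminium hemiacetal from one hydride transfer persists until work-up, so the ester should be reduced only to the aldehyde (partial ester reduction).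

Step 11
Reactants: 17 3-(2-pentyl-1,3-dioxolan-2-yl)propanal
Product: 18 (E)-[3-(2-pentyl-1,3-dioxolan-2-yl)propylidene]hydrazine (used crude)
Conditions: N2H4·H2O (5 equiv), EtOH, 0 °C → rt
Reagents that add atoms: hydrazine, NN
Why: Condensation of the aldehyde with excess hydrazine should give the N-unsubstituted hydrazone, the excess suppressing azine formation and the ketal being stable to the basic medium.

Step 12
Reactants: 12 tert-butyl (Z)-7-[(1S,2R)-3,3-dichloro-4-oxo-2-[(R)-1-(2,4,6-triisopropylphenyl)ethoxy]cyclobutyl]hept-5-enoate, 18 (E)-[3-(2-pentyl-1,3-dioxolan-2-yl)propylidene]hydrazine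
Product: 20 tert-butyl (Z)-7-[(1R,2R,5R)-3,3-dichloro-4-oxo-5-[2-(2-pentyl-1,3-dioxolan-2-yl)ethyl]-2-[(R)-1-(2,4,6-triisopropylphenyl)ethoxy]cyclopentyl]hept-5-enoate, via diazoalkane 19 (not isolated)
Conditions: 18, DMSO (1.1 equiv), (COCl)2 (1.05 equiv), THF, –78 °C; Et3N (2.1 equiv), –78 °C; cold filtration; then 12, THF, –78 → 0 °C; work-up, then Et3N (0.2 equiv), CH2Cl2, rt
Reagents that add atoms: none
Why: The nucleophilic diazo carbon of 19 adds to the strained, chlorine-activated C11 carbonyl of 12 to give a diazonium betaine, and C8 then shifts from C11 to the diazo carbon with loss of N2, so that the four-membered ring C8–C9–C10–C11 becomes the five-membered ring C8–C9–C10–C11–C12 while C11–C12 and C8–C12 are formed and the ω-chain is attached in the same event. The closest known reaction type is the regioselective diazoalkane ring expansion of α,α-dichlorocyclobutanones (Büchner–Curtius–Schlotterbeck type homologation). No ring is closed by cyclisation: the five-membered ring arises by a 1,2-alkyl shift that enlarges the pre-formed four-membered ring by one atom. C8 migrates with retention and C9 is untouched, so both keep the configuration set in step 7, whereas the new centre C12 is epimerisable (α to C11, the only enolisable side) and should settle under thermodynamic control trans to the C8 chain, during the Et3N treatment and again in the acid of step 13. The step needs migration of C8 instead of C10, which the two electron-withdrawing chlorines on C10 secure, and a single homologation at the cyclobutanone carbonyl only, which the loss of ring strain in 20 and the masking of C15 as a dioxolane secure.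

Step 13
Reactants: 20 tert-butyl (Z)-7-[(1R,2R,5R)-3,3-dichloro-4-oxo-5-[2-(2-pentyl-1,3-dioxolan-2-yl)ethyl]-2-[(R)-1-(2,4,6-triisopropylphenyl)ethoxy]cyclopentyl]hept-5-enoate
Product: 21 (Z)-7-[(1R,2R,5R)-3,3-dichloro-2-hydroxy-4-oxo-5-(3-oxooctyl)cyclopentyl]hept-5-enoic acid
Conditions: TFA, CH2Cl2, 0 °C → rt; then H2O/THF, rt
Reagents that add atoms: water, O
Why: Acidolysis through the stabilised benzylic cation (auxiliary ether) and the tert-butyl cation (ester) together with hydrolysis of the dioxolane should unmask the C9 hydroxyl, the C1 acid and the C15 ketone in one operation, while the chlorines on C10 prevent enolisation toward C9 and hence dehydration of the aldol and enolisation toward C12 keeps that centre trans to the C8 chain.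

Step 14
Reactants: 21 (Z)-7-[(1R,2R,5R)-3,3-dichloro-2-hydroxy-4-oxo-5-(3-oxooctyl)cyclopentyl]hept-5-enoic acid
Product: 22 13,14-dihydro-15-keto-PGD2, (Z)-7-[(1R,2R,5S)-5-hydroxy-3-oxo-2-(3-oxooctyl)cyclopentyl]hept-5-enoic acid
Conditions: Bu3SnH (3 equiv, 0.5 M), Et3B (0.2 equiv), air, toluene, 0 °C → rt; MeCN/hexane partition
Reagents that add atoms: none
Why: In this radical chain dechlorination the stannyl radical abstracts the two activated chlorines in turn and each α-keto radical at C10 is quenched by fast hydrogen transfer from Bu3SnH under neutral conditions, so no enolate is formed, β-elimination of the C9 hydroxyl should not occur, and no stereocentre is created or disturbed.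

Compound list
1 | hex-5-ynoic acid | C#CCCCC(=O)O | starting material
2 | tert-butyl hex-5-ynoate | C#CCCCC(=O)OC(C)(C)C | intermediate
3 | tert-butyl 7-hydroxyhept-5-ynoate | OCC#CCCCC(=O)OC(C)(C)C | intermediate
4 | tert-butyl (Z)-7-hydroxyhept-5-enoate | OC/C=C\CCCC(=O)OC(C)(C)C | intermediate
5 | tert-butyl (Z)-7-bromohept-5-enoate | BrC/C=C\CCCC(=O)OC(C)(C)C | intermediate
6 | (R)-1-(2,4,6-triisopropylphenyl)ethanol | C[C@@H](O)c1c(C(C)C)cc(C(C)C)cc1C(C)C | starting material
7 | trichloroethylene | ClC=C(Cl)Cl | starting material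
8 | (E)-1,2-dichlorovinyl (R)-1-(2,4,6-triisopropylphenyl)ethyl ether | C[C@@H](O/C(Cl)=C\Cl)c1c(C(C)C)cc(C(C)C)cc1C(C)C | intermediate
9 | lithium 2-[(R)-1-(2,4,6-triisopropylphenyl)ethoxy]acetylide | C[C@@H](OC#C[Li])c1c(C(C)C)cc(C(C)C)cc1C(C)C | intermediate
10 | tert-butyl (Z)-9-[(R)-1-(2,4,6-triisopropylphenyl)ethoxy]non-5-en-8-ynoate | C[C@@H](OC#CC/C=C\CCCC(=O)OC(C)(C)C)c1c(C(C)C)cc(C(C)C)cc1C(C)C | intermediate
11 | tert-butyl (5Z,8Z)-9-[(R)-1-(2,4,6-triisopropylphenyl)ethoxy]nona-5,8-dienoate | C[C@@H](O/C=C\C/C=C\CCCC(=O)OC(C)(C)C)c1c(C(C)C)cc(C(C)C)cc1C(C)C | intermediate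
12 | tert-butyl (Z)-7-[(1S,2R)-3,3-dichloro-4-oxo-2-[(R)-1-(2,4,6-triisopropylphenyl)ethoxy]cyclobutyl]hept-5-enoate | O=C1C(Cl)(Cl)[C@H](O[C@H](C)c2c(C(C)C)cc(C(C)C)cc2C(C)C)[C@@H]1C/C=C\CCCC(=O)OC(C)(C)C | intermediate
13 | ethyl 4-chloro-4-oxobutanoate | CCOC(=O)CCC(=O)Cl | starting material
14 | pentylmagnesium bromide | CCCCC[Mg]Br | starting material
15 | ethyl 4-oxononanoate | CCCCCC(=O)CCC(=O)OCC | intermediate
16 | ethyl 3-(2-pentyl-1,3-dioxolan-2-yl)propanoate | CCCCCC1(CCC(=O)OCC)OCCO1 | intermediate
17 | 3-(2-pentyl-1,3-dioxolan-2-yl)propanal | CCCCCC1(CCC=O)OCCO1 | intermediate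
18 | (E)-[3-(2-pentyl-1,3-dioxolan-2-yl)propylidene]hydrazine | CCCCCC1(CC/C=N/N)OCCO1 | intermediate
19 | 2-(3-diazopropyl)-2-pentyl-1,3-dioxolane | CCCCCC1(CCC=[N+]=[N-])OCCO1 | intermediate
20 | tert-butyl (Z)-7-[(1R,2R,5R)-3,3-dichloro-4-oxo-5-[2-(2-pentyl-1,3-dioxolan-2-yl)ethyl]-2-[(R)-1-(2,4,6-triisopropylphenyl)ethoxy]cyclopentyl]hept-5-enoate | CCCCCC1(OCCO1)CC[C@H]2C(=O)C(Cl)(Cl)[C@H](O[C@H](C)c3c(C(C)C)cc(C(C)C)cc3C(C)C)[C@@H]2C/C=C\CCCC(=O)OC(C)(C)C | intermediate
21 | (Z)-7-[(1R,2R,5R)-3,3-dichloro-2-hydroxy-4-oxo-5-(3-oxooctyl)cyclopentyl]hept-5-enoic acid | CCCCCC(=O)CC[C@H]1C(=O)C(Cl)(Cl)[C@H](O)[C@@H]1C/C=C\CCCC(=O)O | intermediate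
22 | 13,14-dihydro-15-keto-PGD2, (Z)-7-[(1R,2R,5S)-5-hydroxy-3-oxo-2-(3-oxooctyl)cyclopentyl]hept-5-enoic acid | CCCCCC(=O)CC[C@H]1C(=O)C[C@H](O)[C@@H]1C/C=C\CCCC(=O)O | target

Total step count: 14. Longest linear sequence: 10 steps (steps 1 to 7, then 12 to 14).

Steps most likely to fail

Step 12. The bulky, non-stabilised diazoalkane may add only sluggishly to the hindered carbonyl flanked by CCl2 and C8, so that decay of the diazoalkane (azine formation, protonation) or epoxide formation competes with the ring expansion. The fallback keeps the ring expansion but separates it from the attachment of the ω-chain. It sets out from 12. Diazomethane (Et2O, MeOH cat., 0 °C) should enlarge the ring with the same C8 migration and give tert-butyl (Z)-7-[(1R,2R)-3,3-dichloro-4-oxo-2-[(R)-1-(2,4,6-triisopropylphenyl)ethoxy]cyclopentyl]hept-5-enoate F1, in which C12 is a methylene group. Soft enolisation (TMSOTf, Et3N, CH2Cl2, 0 °C) can only go toward C12, because C10 carries no hydrogen, and should give the C11–C12 trimethylsilyl enol ether F2. Mukaiyama–Michael addition of F2 to commercial oct-1-en-3-one (Sc(OTf)3 cat., CH2Cl2, –78 °C, aqueous work-up) should give tert-butyl (Z)-7-[(1R,2R,5R)-3,3-dichloro-4-oxo-5-(3-oxooctyl)-2-[(R)-1-(2,4,6-triisopropylphenyl)ethoxy]cyclopentyl]hept-5-enoate F3 with the C15 ketone free. TFA in CH2Cl2 then removes the auxiliary and the tert-butyl ester and equilibrates C12, and the route is rejoined at 21.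

Step 14. Reversible addition of the stannyl radical may isomerise the C5=C6 Z-alkene, the C10 radical may cyclise onto that alkene, or the free aldol may dehydrate while tin residues are removed. The fallback replaces the radical reduction of the unprotected acid by a two-electron reduction of the protected compound. It sets out from 20. Zn–Cu couple with NH4Cl in MeOH at rt, where protonation of the zinc enolate should outrun β-elimination, should give tert-butyl (Z)-7-[(1R,2R,5S)-3-oxo-2-[2-(2-pentyl-1,3-dioxolan-2-yl)ethyl]-5-[(R)-1-(2,4,6-triisopropylphenyl)ethoxy]cyclopentyl]hept-5-enoate F4. A short exposure to TFA/H2O/CH2Cl2 at 0 °C then removes auxiliary, tert-butyl ester and dioxolane and comes back to the route at 22.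

Step 5. The lithium acetylide or residual n-BuLi may attack the ester of 5, or react with the allylic bromide by SN2′ displacement or metal–halogen exchange, so that the one-pot alkylation gives little ynol ether. The fallback separates acetylide formation from the C–C coupling. It sets out from 6. The first two stages are run as before, and the acetylide 9 is quenched with MeOH to isolate (R)-1-(ethynyloxy)ethyl-2,4,6-triisopropylbenzene F5. The terminal ynol ether is then allylated with 5 through its copper acetylide (CuI, K2CO3, NaI, DMF, rt), conditions that tolerate esters, and the route is rejoined at 10.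

Further compounds
F1 | step 12 | tert-butyl (Z)-7-[(1R,2R)-3,3-dichloro-4-oxo-2-[(R)-1-(2,4,6-triisopropylphenyl)ethoxy]cyclopentyl]hept-5-enoate | C1C(=O)C(Cl)(Cl)[C@H](O[C@H](C)c2c(C(C)C)cc(C(C)C)cc2C(C)C)[C@@H]1C/C=C\CCCC(=O)OC(C)(C)C
F2 | step 12 | tert-butyl (Z)-7-[(1R,5R)-4,4-dichloro-3-(trimethylsilyloxy)-5-[(R)-1-(2,4,6-triisopropylphenyl)ethoxy]cyclopent-2-en-1-yl]hept-5-enoate | C1=C(O[Si](C)(C)C)C(Cl)(Cl)[C@H](O[C@H](C)c2c(C(C)C)cc(C(C)C)cc2C(C)C)[C@@H]1C/C=C\CCCC(=O)OC(C)(C)C
F3 | step 12 | tert-butyl (Z)-7-[(1R,2R,5R)-3,3-dichloro-4-oxo-5-(3-oxooctyl)-2-[(R)-1-(2,4,6-triisopropylphenyl)ethoxy]cyclopentyl]hept-5-enoate | CCCCCC(=O)CC[C@H]1C(=O)C(Cl)(Cl)[C@H](O[C@H](C)c2c(C(C)C)cc(C(C)C)cc2C(C)C)[C@@H]1C/C=C\CCCC(=O)OC(C)(C)C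
F4 | step 14 | tert-butyl (Z)-7-[(1R,2R,5S)-3-oxo-2-[2-(2-pentyl-1,3-dioxolan-2-yl)ethyl]-5-[(R)-1-(2,4,6-triisopropylphenyl)ethoxy]cyclopentyl]hept-5-enoate | CCCCCC1(OCCO1)CC[C@H]2C(=O)C[C@H](O[C@H](C)c3c(C(C)C)cc(C(C)C)cc3C(C)C)[C@@H]2C/C=C\CCCC(=O)OC(C)(C)C
F5 | step 5 | (R)-1-(ethynyloxy)ethyl-2,4,6-triisopropylbenzene | C[C@@H](OC#C)c1c(C(C)C)cc(C(C)C)cc1C(C)C
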